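**Assumption (one line):** carbons carry the germacrane numbers of the target (C1–C15); the C1–C6-bonded decalin intermediates are named as 1,6-cyclogermacranes; the ring carbon between the two carbonyls of 10 and 12 is configurationally labile (enolised) and is drawn without a descriptor.

**Retrosynthetic overview**
1. Target ⇐ acyl and protecting-group adjustments plus reagent-controlled epoxidation of the 14-hydroxy-1(10)-trans,4-cis-germacradien-12,6-olide 20.
2. 20 ⇐ ring expansion: Grob-type cleavage of the C1–C6 bond of the trans-decalin spiro-epoxide 16 (six- to ten-membered ring, sets the trans-1(10) alkene; the cis-4,5 alkene is inherited from the cyclohexene), then C6 reduction and relactonisation.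
3. 16 ⇐ methylenation and epoxidation of keto lactone 14 ⇐ intramolecular Barbier allylation of β-diketone 12 (ring B and the γ-lactone form together on ring A).
4. 12 ⇐ enone 4 (from cyclohexane-1,3-dione) + Weinreb amide 9 (from (S)-3-hydroxy-γ-butyrolactone) + methyl 2-(bromomethyl)acrylate 11.
5. Ring order: ring A (bought) → ring B + lactone → spiro-epoxide → ten-membered ring → lactone re-closed → 1,10-epoxide.

**Route**

Step 1
Reactants: 1 cyclohexane-1,3-dione
Product: 2 3-ethoxycyclohex-2-en-1-one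
Conditions: EtOH, p-TsOH (cat.), toluene, reflux, Dean–Stark
Reagents that add atoms: ethanol, CCO
Why: Acid-catalysed O-alkylation of the enolised 1,3-dione (vinylogous ester formation) driven by azeotropic removal of water; no stereocentre.

Step 2
Reactants: 2 3-ethoxycyclohex-2-en-1-one
Product: 4 3-{[(4-methoxybenzyl)oxy]methyl}cyclohex-2-en-1-one, via carbinol adduct 3 (not isolated)
Conditions: Bu3SnCH2OPMB, n-BuLi, THF, −78 °C; add 2; then 1 M HCl, 0 °C → rt
Reagents that add atoms: tributyl{[(4-methoxybenzyl)oxy]methyl}stannane, CCCC[Sn](CCCC)(CCCC)COCc1ccc(OC)cc1; water, O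
Why: Stork–Danheiser sequence: 1,2-addition of the α-alkoxymethyllithium (Sn–Li exchange) to the vinylogous ester, then acid hydrolysis with allylic transposition, gives the 3-substituted enone carrying C15; no stereocentre is kept.

Step 3
Reactants: 5 (S)-3-hydroxy-γ-butyrolactone
Product: 6 (S)-4-[(tert-butyldimethylsilyl)oxy]dihydrofuran-2(3H)-one
Conditions: TBSCl, imidazole, DMF, rt
Reagents that add atoms: tert-butyldimethylsilyl chloride, CC(C)(C)[Si](C)(C)Cl
Why: Standard silylation of the secondary alcohol; the chiral-pool stereocentre (future C8, S) is untouched.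

Step 4
Reactants: 6 (S)-4-[(tert-butyldimethylsilyl)oxy]dihydrofuran-2(3H)-one
Product: 7 (S)-3-[(tert-butyldimethylsilyl)oxy]-4-hydroxy-N-methoxy-N-methylbutanamide
Conditions: MeNH(OMe)·HCl, AlMe3, CH2Cl2, 0 °C → rt
Reagents that add atoms: N,O-dimethylhydroxylamine hydrochloride, CNOC.Cl
Why: Weinreb aminolysis of the lactone by the aluminium amide (acyl C–O cleavage only) frees the primary alcohol (C7) and activates C10 as an acyl donor; C8 is not involved.

Step 5
Reactants: 7 (S)-3-[(tert-butyldimethylsilyl)oxy]-4-hydroxy-N-methoxy-N-methylbutanamide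
Product: 8 (S)-3-[(tert-butyldimethylsilyl)oxy]-N-methoxy-N-methyl-4-oxobutanamide
Conditions: Dess–Martin periodinane, NaHCO3, CH2Cl2, rt
Reagents that add atoms: none
Why: Buffered Dess–Martin oxidation gives the α-silyloxy aldehyde under neutral conditions, so C8 does not epimerise.

Step 6
Reactants: 8 (S)-3-[(tert-butyldimethylsilyl)oxy]-N-methoxy-N-methyl-4-oxobutanamide
Product: 9 (S)-3-[(tert-butyldimethylsilyl)oxy]-N-methoxy-N-methylpent-4-enamide
Conditions: Ph3PCH3Br, KHMDS, THF, −78 → 0 °C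
Reagents that add atoms: methyltriphenylphosphonium bromide, C[P+](c1ccccc1)(c1ccccc1)c1ccccc1.[Br-]
Why: Wittig methylenation with a non-stabilised ylide at low temperature turns the aldehyde into the vinyl group needed for cross-metathesis without touching C8.

Step 7
Reactants: 4 3-{[(4-methoxybenzyl)oxy]methyl}cyclohex-2-en-1-one; 9 (S)-3-[(tert-butyldimethylsilyl)oxy]-N-methoxy-N-methylpent-4-enamide
Product: 10 6-{(3S)-3-[(tert-butyldimethylsilyl)oxy]pent-4-enoyl}-3-{[(4-methoxybenzyl)oxy]methyl}cyclohex-2-en-1-one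
Conditions: LDA, THF, −78 °C, 4 (2.1 equiv); then 9, −78 → −10 °C; aq. NH4Cl
Reagents that add atoms: none
Why: Crossed Claisen-type acylation: the kinetic α′-lithium enolate of the enone attacks the Weinreb amide and forms the C1–C10 bond; the new C1 centre lies between two carbonyls and is deliberately left labile.

Step 8
Reactants: 10 6-{(3S)-3-[(tert-butyldimethylsilyl)oxy]pent-4-enoyl}-3-{[(4-methoxybenzyl)oxy]methyl}cyclohex-2-en-1-one; 11 methyl 2-(bromomethyl)acrylate
Product: 12 methyl (2Z,4S)-2-(bromomethyl)-4-[(tert-butyldimethylsilyl)oxy]-6-(4-{[(4-methoxybenzyl)oxy]methyl}-2-oxocyclohex-3-en-1-yl)-6-oxohex-2-enoate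
Conditions: 11 (5 equiv), Hoveyda–Grubbs II (10 mol %), CH2Cl2, 40 °C
Reagents that add atoms: none
Why: Olefin cross-metathesis of the terminal alkene with the 1,1-disubstituted acrylate (ethene lost) gives the thermodynamically preferred trisubstituted enoate with C8 trans to CO2Me, the geometry needed for the chair allylation.

Step 9
Reactants: 12 methyl (2Z,4S)-2-(bromomethyl)-4-[(tert-butyldimethylsilyl)oxy]-6-(4-{[(4-methoxybenzyl)oxy]methyl}-2-oxocyclohex-3-en-1-yl)-6-oxohex-2-enoate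
Product: 14 (1R,6R,7R,8S)-keto lactone (trans-decalin), via hydroxy ester 13 (not isolated)
Conditions: In powder, THF–H2O (4:1), 0.005 M, rt; then PPTS (cat.), CH2Cl2, rt
Reagents that add atoms: none
Why: Intramolecular indium Barbier 2-(alkoxycarbonyl)allylation (SE2′, closed chair transition state) of the C6 carbonyl closes ring B; the equatorial C8–OTBS and the (Z)-allyl unit fix C7 (R) and place O6 axial, while the labile C1 is funnelled through the all-equatorial, trans-fused transition state (dynamic kinetic resolution); the tertiary alkoxide then lactonises onto the methyl ester.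

Step 10
Reactants: 14 (1R,6R,7R,8S)-keto lactone
Product: 15 (1S,6S,7R,8S)-10(14)-methylene lactone
Conditions: Zn, CH2Br2, TiCl4 (Lombardo reagent), THF–CH2Cl2, 0 °C → rt
Reagents that add atoms: dibromomethane, BrCBr
Why: Lombardo–Takai methylenation is non-basic and ketone-selective, so the lactone, the β-acyloxy ketone array and C1 survive while C14 is installed (the CIP labels of C1 and C6 change without any change in geometry).

Step 11
Reactants: 15 (1S,6S,7R,8S)-10(14)-methylene lactone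
Product: 16 (1R,6R,7R,8S,10R)-10,14-epoxy lactone
Conditions: m-CPBA, NaHCO3, CH2Cl2, 0 °C
Reagents that add atoms: m-chloroperoxybenzoic acid, O=C(OO)c1cccc(Cl)c1
Why: Prilezhaev epoxidation picks the 1,1-disubstituted alkene (C4=C5 is deactivated by two allylic C–O bonds and a neopentyl position, the acrylate is inert) and attacks the equatorial face because the axial face is blocked by the 1,3-diaxial lactone oxygen, so the C10–O bond ends equatorial, antiperiplanar to C1–C6.

Step 12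
Reactants: 16 (1R,6R,7R,8S,10R)-10,14-epoxy lactone
Product: 20 (1(10)Z,4E,6R,7S,8S)-8-[(tert-butyldimethylsilyl)oxy]-14-hydroxy-15-[(4-methoxybenzyl)oxy]germacra-1(10),4,11(13)-trien-12,6-olide, via ring-opened titanium alkoxide 17 (not isolated), via cyclodecadienone 18 (not isolated), via 6-hydroxy ester 19 (not isolated)
Conditions: Ti(OiPr)4 (2.5 equiv), i-PrOH, toluene, 60 °C; then −78 °C, MeOH, CeCl3·7H2O, NaBH4, → 0 °C; PPTS work-up
Reagents that add atoms: none
Why: Proposed new method: titanium isopropoxide opens the γ-lactone by transesterification and leaves the tertiary C6–O–Ti alkoxide, the same titanium activates the equatorial spiro-epoxide through a six-membered chelate, and a concerted Grob-type fragmentation then breaks the antiperiplanar C1–C6 bond to give the C6 ketone, the C1=C10 alkene with C2 trans to C9 (CIP Z) and the C14 alkoxide, i.e. the six- to ten-membered ring expansion; the closest known reactions are the Ti(OiPr)4-mediated epoxy-alcohol (Holton-type Grob) fragmentation of a free γ,δ-epoxy alcohol and Ti(OR)4-catalysed transesterification, here coupled so that the lactone that protected O6 during the epoxidation is itself the trigger; in-flask Luche reduction (Felkin–Anh attack anti to the C7 alkenyl group on the conformer with C5–C6 and C7–C8 antiperiplanar) sets C6 (R) and the alkoxide relactonises to the trans-fused 12,6-olide.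

Step 13
Reactants: 20 (1(10)Z,4E,6R,7S,8S)-8-[(tert-butyldimethylsilyl)oxy]-14-hydroxy-15-[(4-methoxybenzyl)oxy]germacra-1(10),4,11(13)-trien-12,6-olide
Product: 22 (1R,4E,6R,7S,8S,10S)-14-acetoxy-1,10-epoxy-8-[(tert-butyldimethylsilyl)oxy]-15-[(4-methoxybenzyl)oxy]germacra-4,11(13)-dien-12,6-olide, via epoxy alcohol 21 (not isolated)
Conditions: Ti(OiPr)4 (cat.), L-(+)-DIPT, t-BuOOH, 4 Å MS, CH2Cl2, −20 °C; then P(OMe)3; Ac2O, Et3N, DMAP, 0 °C
Reagents that add atoms: tert-butyl hydroperoxide, CC(C)(C)OO; acetic anhydride, CC(=O)OC(C)=O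
Why: Sharpless asymmetric epoxidation of the only allylic alcohol present; L-(+)-tartrate, the enantiomer that gives (2S)-epoxy alcohols from primary allylic alcohols, delivers oxygen to the face that makes C10 (S) and C1 (R); in situ acetylation then caps the 2,3-epoxy alcohol.

Step 14
Reactants: 22 (1R,4E,6R,7S,8S,10S)-14-acetoxy-1,10-epoxy-8-[(tert-butyldimethylsilyl)oxy]-15-[(4-methoxybenzyl)oxy]germacra-4,11(13)-dien-12,6-olide
Product: 23 (1R,4E,6R,7R,8S,10S)-14-acetoxy-1,10-epoxy-8-hydroxy-15-[(4-methoxybenzyl)oxy]germacra-4,11(13)-dien-12,6-olide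
Conditions: HF·pyridine, pyridine, THF, 0 °C → rt
Reagents that add atoms: none
Why: Pyridine-buffered HF cleaves the secondary silyl ether while the trisubstituted epoxide, acetate, PMB ether and α-methylene lactone are tolerated; no stereocentre changes.

Step 15
Reactants: 23 (1R,4E,6R,7R,8S,10S)-14-acetoxy-1,10-epoxy-8-hydroxy-15-[(4-methoxybenzyl)oxy]germacra-4,11(13)-dien-12,6-olide
Product: 24 (1R,4E,6R,7R,8S,10S)-14-acetoxy-1,10-epoxy-8-(methacryloyloxy)-15-[(4-methoxybenzyl)oxy]germacra-4,11(13)-dien-12,6-olide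
Conditions: methacrylic anhydride, Et3N, DMAP, CH2Cl2, 0 °C → rt
Reagents that add atoms: methacrylic anhydride, C=C(C)C(=O)OC(=O)C(C)=C
Why: DMAP-catalysed acylation of the only free hydroxyl, with retention at C8.

Step 16
Reactants: 24 (1R,4E,6R,7R,8S,10S)-14-acetoxy-1,10-epoxy-8-(methacryloyloxy)-15-[(4-methoxybenzyl)oxy]germacra-4,11(13)-dien-12,6-olide
Product: 25 (1R,4E,6R,7R,8S,10S)-14-acetoxy-1,10-epoxy-15-hydroxy-8-(methacryloyloxy)germacra-4,11(13)-dien-12,6-olide
Conditions: DDQ, CH2Cl2–pH 7 buffer, 0 °C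
Reagents that add atoms: none
Why: Oxidative cleavage of the PMB ether under neutral conditions frees the C15 alcohol without touching the epoxide, esters or alkenes.

**Compound list**

1 | cyclohexane-1,3-dione | O=C1CCCC(=O)C1 | starting material
2 | 3-ethoxycyclohex-2-en-1-one | CCOC1=CC(=O)CCC1 | intermediate
3 | 3-ethoxy-1-{[(4-methoxybenzyl)oxy]methyl}cyclohex-2-en-1-ol (racemic, not isolated) | CCOC1=CC(O)(COCc2ccc(OC)cc2)CCC1 | intermediate
4 | 3-{[(4-methoxybenzyl)oxy]methyl}cyclohex-2-en-1-one | O=C1C=C(COCc2ccc(OC)cc2)CCC1 | intermediate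
5 | (S)-3-hydroxy-γ-butyrolactone [(S)-4-hydroxydihydrofuran-2(3H)-one] | O=C1C[C@H](O)CO1 | starting material
6 | (S)-4-[(tert-butyldimethylsilyl)oxy]dihydrofuran-2(3H)-one | O=C1C[C@H](O[Si](C)(C)C(C)(C)C)CO1 | intermediate
7 | (S)-3-[(tert-butyldimethylsilyl)oxy]-4-hydroxy-N-methoxy-N-methylbutanamide | CON(C)C(=O)C[C@H](O[Si](C)(C)C(C)(C)C)CO | intermediate
8 | (S)-3-[(tert-butyldimethylsilyl)oxy]-N-methoxy-N-methyl-4-oxobutanamide | CON(C)C(=O)C[C@H](O[Si](C)(C)C(C)(C)C)C=O | intermediate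
9 | (S)-3-[(tert-butyldimethylsilyl)oxy]-N-methoxy-N-methylpent-4-enamide | CON(C)C(=O)C[C@H](O[Si](C)(C)C(C)(C)C)C=C | intermediate
10 | 6-{(3S)-3-[(tert-butyldimethylsilyl)oxy]pent-4-enoyl}-3-{[(4-methoxybenzyl)oxy]methyl}cyclohex-2-en-1-one (β-diketone, ring C6 labile) | C=C[C@@H](O[Si](C)(C)C(C)(C)C)CC(=O)C1CCC(COCc2ccc(OC)cc2)=CC1=O | intermediate
11 | methyl 2-(bromomethyl)acrylate | C=C(CBr)C(=O)OC | starting material
12 | methyl (2Z,4S)-2-(bromomethyl)-4-[(tert-butyldimethylsilyl)oxy]-6-(4-{[(4-methoxybenzyl)oxy]methyl}-2-oxocyclohex-3-en-1-yl)-6-oxohex-2-enoate | COC(=O)/C(CBr)=C/[C@@H](O[Si](C)(C)C(C)(C)C)CC(=O)C1CCC(COCc2ccc(OC)cc2)=CC1=O | intermediate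
13 | methyl (1R,6R,7R,8S)-8-[(tert-butyldimethylsilyl)oxy]-6-hydroxy-15-[(4-methoxybenzyl)oxy]-10-oxo-14-nor-1,6-cyclogermacra-4,11(13)-dien-12-oate (trans-decalin, not isolated) | C=C(C(=O)OC)[C@@H]1[C@@H](O[Si](C)(C)C(C)(C)C)CC(=O)[C@@H]2CCC(COCc3ccc(OC)cc3)=C[C@@]12O | intermediate
14 | (1R,6R,7R,8S)-8-[(tert-butyldimethylsilyl)oxy]-15-[(4-methoxybenzyl)oxy]-10-oxo-14-nor-1,6-cyclogermacra-4,11(13)-dien-12,6-olide (trans-decalin, cis-fused α-methylene lactone) | C=C1C(=O)O[C@@]23C=C(COCc4ccc(OC)cc4)CC[C@H]2C(=O)C[C@H](O[Si](C)(C)C(C)(C)C)[C@@H]13 | intermediate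
15 | (1S,6S,7R,8S)-8-[(tert-butyldimethylsilyl)oxy]-15-[(4-methoxybenzyl)oxy]-1,6-cyclogermacra-4,10(14),11(13)-trien-12,6-olide | C=C1C(=O)O[C@@]23C=C(COCc4ccc(OC)cc4)CC[C@H]2C(=C)C[C@H](O[Si](C)(C)C(C)(C)C)[C@@H]13 | intermediate
16 | (1R,6R,7R,8S,10R)-10,14-epoxy-8-[(tert-butyldimethylsilyl)oxy]-15-[(4-methoxybenzyl)oxy]-1,6-cyclogermacra-4,11(13)-dien-12,6-olide (epoxide C–O equatorial) | C=C1C(=O)O[C@@]23C=C(COCc4ccc(OC)cc4)CC[C@H]2[C@@]5(CO5)C[C@H](O[Si](C)(C)C(C)(C)C)[C@@H]13 | intermediate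
17 | isopropyl (1R,6R,7R,8S,10R)-10,14-epoxy-8-[(tert-butyldimethylsilyl)oxy]-6-hydroxy-15-[(4-methoxybenzyl)oxy]-1,6-cyclogermacra-4,11(13)-dien-12-oate (present as its C6 titanium alkoxide, not isolated) | C=C(C(=O)OC(C)C)[C@@H]1[C@@H](O[Si](C)(C)C(C)(C)C)C[C@]3(CO3)[C@@H]2CCC(COCc4ccc(OC)cc4)=C[C@@]12O | intermediate
18 | isopropyl (1(10)Z,4E,7R,8S)-8-[(tert-butyldimethylsilyl)oxy]-14-hydroxy-15-[(4-methoxybenzyl)oxy]-6-oxogermacra-1(10),4,11(13)-trien-12-oate (not isolated) | C=C(C(=O)OC(C)C)[C@@H]1[C@@H](O[Si](C)(C)C(C)(C)C)C/C(CO)=C/CC/C(COCc2ccc(OC)cc2)=C\C1=O | intermediate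
19 | isopropyl (1(10)Z,4E,6R,7S,8S)-8-[(tert-butyldimethylsilyl)oxy]-6,14-dihydroxy-15-[(4-methoxybenzyl)oxy]germacra-1(10),4,11(13)-trien-12-oate (not isolated) | C=C(C(=O)OC(C)C)[C@@H]1[C@@H](O[Si](C)(C)C(C)(C)C)C/C(CO)=C/CC/C(COCc2ccc(OC)cc2)=C\[C@H]1O | intermediate
20 | (1(10)Z,4E,6R,7S,8S)-8-[(tert-butyldimethylsilyl)oxy]-14-hydroxy-15-[(4-methoxybenzyl)oxy]germacra-1(10),4,11(13)-trien-12,6-olide (ring geometry: 1(10) trans, 4,5 cis; trans-fused lactone) | CC(C)(C)[Si](C)(C)O[C@H]1C/C(CO)=C/CC/C(COCc3ccc(OC)cc3)=C\[C@H]2OC(=O)C(=C)[C@H]12 | intermediate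
21 | (1R,4E,6R,7S,8S,10S)-1,10-epoxy-8-[(tert-butyldimethylsilyl)oxy]-14-hydroxy-15-[(4-methoxybenzyl)oxy]germacra-4,11(13)-dien-12,6-olide (not isolated) | CC(C)(C)[Si](C)(C)O[C@H]1C[C@@]2(CO)O[C@@H]2CC/C(COCc3ccc(OC)cc3)=C\[C@H]2OC(=O)C(=C)[C@H]12 | intermediate
22 | (1R,4E,6R,7S,8S,10S)-14-acetoxy-1,10-epoxy-8-[(tert-butyldimethylsilyl)oxy]-15-[(4-methoxybenzyl)oxy]germacra-4,11(13)-dien-12,6-olide | CC(C)(C)[Si](C)(C)O[C@H]1C[C@@]2(COC(C)=O)O[C@@H]2CC/C(COCc3ccc(OC)cc3)=C\[C@H]2OC(=O)C(=C)[C@H]12 | intermediate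
23 | (1R,4E,6R,7R,8S,10S)-14-acetoxy-1,10-epoxy-8-hydroxy-15-[(4-methoxybenzyl)oxy]germacra-4,11(13)-dien-12,6-olide | O[C@H]1C[C@@]2(COC(C)=O)O[C@@H]2CC/C(COCc3ccc(OC)cc3)=C\[C@H]2OC(=O)C(=C)[C@H]12 | intermediate
24 | (1R,4E,6R,7R,8S,10S)-14-acetoxy-1,10-epoxy-8-(methacryloyloxy)-15-[(4-methoxybenzyl)oxy]germacra-4,11(13)-dien-12,6-olide | C=C(C)C(=O)O[C@H]1C[C@@]2(COC(C)=O)O[C@@H]2CC/C(COCc3ccc(OC)cc3)=C\[C@H]2OC(=O)C(=C)[C@H]12 | intermediate
25 | (1R,4E,6R,7R,8S,10S)-14-acetoxy-1,10-epoxy-15-hydroxy-8-(methacryloyloxy)germacra-4,11(13)-dien-12,6-olide | C=C(C)C(=O)O[C@H]1C[C@@]2(COC(C)=O)O[C@@H]2CC/C(CO)=C\[C@H]2OC(=O)C(=C)[C@H]12 | target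

**Count and risks**

Total step count: 16. Longest linear sequence: 14 steps (5 → 25, steps 3–16); the ring-A branch (steps 1–2) joins at step 7.

The three steps most likely to fail are steps 9, 12 and 13.

Step 9 may fail because the allylindium has to add to the less electrophilic, enolised enone carbonyl of a β-diketone, in competition with α-attack on C10, and the preceding cross-metathesis onto a hindered allylic silyl ether is itself demanding. The fallback sets out from aldehyde 8 and removes both problems by replacing the allyl bromide with an allylsilane. Horner–Wadsworth–Emmons olefination of 8 with methyl 2-(dimethoxyphosphoryl)-3-(trimethylsilyl)propanoate (NaH, THF) gives methyl (2Z,4S)-4-[(tert-butyldimethylsilyl)oxy]-6-[methoxy(methyl)amino]-6-oxo-2-[(trimethylsilyl)methyl]hex-2-enoate F1. F1 is not an alkylating agent and is a poor Michael acceptor, so it can acylate the lithium enolate of 4 to give the β-diketone allylsilane F2. TiCl4 in CH2Cl2 at −78 °C then chelates and activates the β-diketone for an intramolecular Hosomi–Sakurai allylation through the same equatorially substituted ring-B chair; PPTS closes the lactone (through 13) and the route is rejoined at 14.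

Step 12, the proposed new cascade, may fail if the hindered lactone does not open below the temperature at which ketone 18 isomerises (its C7–H is flanked by the ketone and the acrylate). The fallback uses only known chemistry and sets out from 16. LiOH in THF–H2O gives the hydroxy acid F3 as its lithium salt, and MeI with K2CO3 in DMF gives the hydroxy methyl ester F4. The free γ,δ-epoxy alcohol F4 then undergoes the known Ti(OiPr)4-mediated epoxy-alcohol fragmentation in CH2Cl2 at room temperature to keto ester F5. Luche reduction gives the 6-hydroxy ester F6, which lactonises with PPTS and returns to the route at 20; isolating F5 also permits a reagent-controlled reduction if the C6 selectivity is poor.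

Step 13 may fail because the allylic alcohol is 2,3-cis-trisubstituted and sits in a ten-membered ring, so the Sharpless epoxidation may be slow or mismatched with the ring conformation. The fallback sets out from 20 and relies on substrate control: acetylation (Ac2O, pyridine) gives the 14-acetate F7, and m-CPBA with NaHCO3 in CH2Cl2 at 0 °C then epoxidises the strained trans 1(10)-alkene from its exposed outer face in preference to the doubly deactivated cis 4,5-alkene, returning to the route at 22.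

**Further compounds**

F1 | step 9 | methyl (2Z,4S)-4-[(tert-butyldimethylsilyl)oxy]-6-[methoxy(methyl)amino]-6-oxo-2-[(trimethylsilyl)methyl]hex-2-enoate | COC(=O)/C(C[Si](C)(C)C)=C/[C@@H](O[Si](C)(C)C(C)(C)C)CC(=O)N(C)OC
F2 | step 9 | methyl (2Z,4S)-4-[(tert-butyldimethylsilyl)oxy]-6-(4-{[(4-methoxybenzyl)oxy]methyl}-2-oxocyclohex-3-en-1-yl)-6-oxo-2-[(trimethylsilyl)methyl]hex-2-enoate | COC(=O)/C(C[Si](C)(C)C)=C/[C@@H](O[Si](C)(C)C(C)(C)C)CC(=O)C1CCC(COCc2ccc(OC)cc2)=CC1=O
F3 | step 12 | (1R,6R,7R,8S,10R)-10,14-epoxy-8-[(tert-butyldimethylsilyl)oxy]-6-hydroxy-15-[(4-methoxybenzyl)oxy]-1,6-cyclogermacra-4,11(13)-dien-12-oic acid (handled as lithium salt) | C=C(C(=O)O)[C@@H]1[C@@H](O[Si](C)(C)C(C)(C)C)C[C@]3(CO3)[C@@H]2CCC(COCc4ccc(OC)cc4)=C[C@@]12O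
F4 | step 12 | methyl (1R,6R,7R,8S,10R)-10,14-epoxy-8-[(tert-butyldimethylsilyl)oxy]-6-hydroxy-15-[(4-methoxybenzyl)oxy]-1,6-cyclogermacra-4,11(13)-dien-12-oate | C=C(C(=O)OC)[C@@H]1[C@@H](O[Si](C)(C)C(C)(C)C)C[C@]3(CO3)[C@@H]2CCC(COCc4ccc(OC)cc4)=C[C@@]12O
F5 | step 12 | methyl (1(10)Z,4E,7R,8S)-8-[(tert-butyldimethylsilyl)oxy]-14-hydroxy-15-[(4-methoxybenzyl)oxy]-6-oxogermacra-1(10),4,11(13)-trien-12-oate | C=C(C(=O)OC)[C@@H]1[C@@H](O[Si](C)(C)C(C)(C)C)C/C(CO)=C/CC/C(COCc2ccc(OC)cc2)=C\C1=O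
F6 | step 12 | methyl (1(10)Z,4E,6R,7S,8S)-8-[(tert-butyldimethylsilyl)oxy]-6,14-dihydroxy-15-[(4-methoxybenzyl)oxy]germacra-1(10),4,11(13)-trien-12-oate | C=C(C(=O)OC)[C@@H]1[C@@H](O[Si](C)(C)C(C)(C)C)C/C(CO)=C/CC/C(COCc2ccc(OC)cc2)=C\[C@H]1O
F7 | step 13 | (1(10)Z,4E,6R,7S,8S)-14-acetoxy-8-[(tert-butyldimethylsilyl)oxy]-15-[(4-methoxybenzyl)oxy]germacra-1(10),4,11(13)-trien-12,6-olide | CC(C)(C)[Si](C)(C)O[C@H]1C/C(COC(C)=O)=C/CC/C(COCc3ccc(OC)cc3)=C\[C@H]2OC(=O)C(=C)[C@H]12
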